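The decalin is numbered as in labdanes. Everything rests on cutting ring A at C4–C5, the bond joining the gem-dimethyl carbon to the ring-fusion methine beside the C6 oxygen. With C6 raised to a ketone, C5 is an enol carbon and C4 a tertiary cation, so ring A closes last by intramolecular SN1 tert-alkylation of a silyl enol ether of ring B, forming the quaternary C4 and the C5 stereocentre in one operation. The precursor is a monocyclic cyclohexene (ring B, from an asymmetric Diels–Alder reaction) bearing the C9 ester, the quaternary C10 with a 4-methoxy-4-methylpentyl chain and the C5=C6 silyl enol ether fixed by conjugate addition. C17 and the side chain follow.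

Key step: step 6

Numbering: C4 = CMe2, C5/C10 = ring fusion, C6 = acetoxy carbon, C7=C8, C17 = CH2O carbon on C8, C9 carries the C11–C16 chain.

Assumption: the sense of induction of the oxazaborolidinium catalyst (step 2) and of the palladium/bisphosphine ligand (step 15) is taken from the accepted models; if either proves opposite, the mirror-image catalyst or ligand is used.

Step 1
Reactants: 1 (E)-pent-3-en-2-one
Product: 2 (E)-triisopropyl(penta-1,3-dien-2-yloxy)silane
Conditions: TIPSOTf, Et3N, CH2Cl2, 0 °C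
Reagents that add atoms: triisopropylsilyl trifluoromethanesulfonate, CC(C)[Si](OS(=O)(=O)C(F)(F)F)(C(C)C)C(C)C
Why: Soft enolisation of the methyl ketone on its CH3 side (silyl enol ether formation with a silyl triflate and an amine) should give the cross-conjugated 2-silyloxy diene with the E-propenyl group unchanged.

Step 2
Reactants: 2 (E)-triisopropyl(penta-1,3-dien-2-yloxy)silane; 3 2,2,2-trifluoroethyl prop-2-enoate
Product: 4 2,2,2-trifluoroethyl (1R,2S)-2-methyl-4-[(triisopropylsilyl)oxy]cyclohex-3-ene-1-carboxylate (methyl cis to the ester)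
Conditions: (S)-3,3-diphenyl-1-(o-tolyl)tetrahydro-1H,3H-pyrrolo[1,2-c][1,3,2]oxazaborole·HNTf2 (10 mol%), CH2Cl2, −78 to −40 °C
Reagents that add atoms: none
Why: Catalytic asymmetric Diels–Alder reaction in which the 2-silyloxy and 1-methyl groups of the diene both send its CH2 terminus to the acrylate β-carbon, the chiral oxazaborolidinium cation blocks one face of the bound acrylate and so sets the ester-bearing carbon (later C9), and endo addition places the methyl cis (this centre is erased in step 3).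

Step 3
Reactants: 4 2,2,2-trifluoroethyl (1R,2S)-2-methyl-4-[(triisopropylsilyl)oxy]cyclohex-3-ene-1-carboxylate
Product: 5 2,2,2-trifluoroethyl (1R)-2-methyl-4-oxocyclohex-2-ene-1-carboxylate
Conditions: Pd(OAc)2 (1.05 equiv), DMSO, 45 °C
Reagents that add atoms: none
Why: Saegusa–Ito oxidation, in which palladation of the silyl enol ether and β-hydride elimination of the only available β-hydrogen (on the methyl-bearing carbon) should give the 3-methyl enone regiospecifically under non-basic conditions that leave the ester-bearing stereocentre intact.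

Step 4
Reactants: 6 5-bromo-2-methylpent-2-ene
Product: 7 5-bromo-2-methoxy-2-methylpentane
Conditions: MeOH, H2SO4 (cat.), 40 °C
Reagents that add atoms: methanol, CO
Why: Acid-catalysed Markovnikov addition of methanol to the trisubstituted alkene through the tertiary cation should give the tertiary methyl ether, a masked tertiary cation that tolerates Grignard formation.

Step 5
Reactants: 5 2,2,2-trifluoroethyl (1R)-2-methyl-4-oxocyclohex-2-ene-1-carboxylate; 7 5-bromo-2-methoxy-2-methylpentane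
Product: 9 2,2,2-trifluoroethyl (1R,2R)-2-(4-methoxy-4-methylpentyl)-2-methyl-4-[(trimethylsilyl)oxy]cyclohex-3-ene-1-carboxylate, via (4-methoxy-4-methylpentyl)magnesium bromide 8 (not isolated)
Conditions: 7, Mg, THF, rt; then CuBr·SMe2 (10 mol%), TMSCl, HMPA, 5, THF, −78 °C; Et3N, pentane, filtration
Reagents that add atoms: chlorotrimethylsilane, C[Si](C)(C)Cl
Why: Copper-catalysed, TMSCl-accelerated 1,4-addition of the Grignard reagent (conjugate addition with in situ silylation of the enolate) should take place anti to the pseudo-axial ester on the neighbouring carbon, which sets the quaternary C10 with the methyl cis to the ester, and fixes the enol double bond at C5=C6.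

Step 6
Reactants: 9 2,2,2-trifluoroethyl (1R,2R)-2-(4-methoxy-4-methylpentyl)-2-methyl-4-[(trimethylsilyl)oxy]cyclohex-3-ene-1-carboxylate
Product: 11 2,2,2-trifluoroethyl (1R,4aR,8aR)-5,5,8a-trimethyl-4-oxodecahydronaphthalene-1-carboxylate (trans-fused), via cis-fused C5 epimer 10 (not isolated)
Conditions: TiCl4 (2.2 equiv), CH2Cl2, −78 to −40 °C; aq. NaHCO3 work-up; then DBU (0.3 equiv), toluene, 50 °C
Reagents that add atoms: none
Why: TiCl4 ionises the tertiary methyl ether to the C4 tertiary cation, which is captured by C5 of the silyl enol ether with loss of the silyl group, an intramolecular SN1 α-tert-alkylation whose closest known type is the TiCl4-mediated alkylation of silyl enol ethers with tertiary halides or ethers. Ring A closes in the 6-(enolexo)-exo mode, the enol double bond lying outside the ring being formed. The new C5 centre is α to the C6 ketone and is set under thermodynamic control by the quaternary C10: the kinetic ring fusion (cis expected, 10) is equilibrated by DBU to the trans-decalone with the C10 methyl axial and the C9 ester equatorial. C4 becomes quaternary but is not stereogenic. The step needs bond formation at C5 and not at C7 or at oxygen, which is secured by the position of the enol double bond fixed in step 5 and by the eight-membered ring that O-alkylation would require. Alkene formed by proton loss from the cation should be returned to the cation by the HCl and TiCl4 present.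

Step 7
Reactants: 11 2,2,2-trifluoroethyl (1R,4aR,8aR)-5,5,8a-trimethyl-4-oxodecahydronaphthalene-1-carboxylate
Product: 12 2,2,2-trifluoroethyl (1R,4aR,8aR)-5,5,8a-trimethyl-4-oxo-1,4,4a,5,6,7,8,8a-octahydronaphthalene-1-carboxylate
Conditions: IBX, DMSO/toluene, 70 °C
Reagents that add atoms: none
Why: IBX dehydrogenation of the ketone via its enol should give the C7=C8 enone only, because the other α-carbon (C5) has no hydrogen-bearing β-carbon.

Step 8
Reactants: 13 (4-methoxyphenyl)methanol; 14 tributyl(iodomethyl)stannane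
Product: 15 tributyl{[(4-methoxyphenyl)methoxy]methyl}stannane
Conditions: NaH, THF/DMF, 0 °C to rt
Reagents that add atoms: none
Why: Williamson ether synthesis, SN2 displacement of iodide from the iodomethylstannane by the alkoxide.

Step 9
Reactants: 12 2,2,2-trifluoroethyl (1R,4aR,8aR)-5,5,8a-trimethyl-4-oxo-1,4,4a,5,6,7,8,8a-octahydronaphthalene-1-carboxylate; 15 tributyl{[(4-methoxyphenyl)methoxy]methyl}stannane
Product: 18 2,2,2-trifluoroethyl (1R,2S,4aR,8aR)-2-{[(4-methoxyphenyl)methoxy]methyl}-5,5,8a-trimethyl-4-[(trimethylsilyl)oxy]-1,2,4a,5,6,7,8,8a-octahydronaphthalene-1-carboxylate, via {[(4-methoxyphenyl)methoxy]methyl}lithium 16 (not isolated), via lithium bis(alkoxymethyl)cuprate 17 (not isolated)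
Conditions: 15, n-BuLi, THF, −78 °C; CuBr·SMe2 (0.5 equiv per Li), −78 °C; then TMSCl, 12, −78 °C
Reagents that add atoms: chlorotrimethylsilane, C[Si](C)(C)Cl
Why: Tin–lithium exchange, transmetalation to the Gilman cuprate and TMSCl-assisted 1,4-addition to the enone should place the C17 carbon on C8, expected anti to the C9 ester, the new C8 centre being erased in step 10.

Step 10
Reactants: 18 2,2,2-trifluoroethyl (1R,2S,4aR,8aR)-2-{[(4-methoxyphenyl)methoxy]methyl}-5,5,8a-trimethyl-4-[(trimethylsilyl)oxy]-1,2,4a,5,6,7,8,8a-octahydronaphthalene-1-carboxylate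
Product: 19 2,2,2-trifluoroethyl (1S,4aR,8aR)-2-{[(4-methoxyphenyl)methoxy]methyl}-5,5,8a-trimethyl-4-oxo-1,4,4a,5,6,7,8,8a-octahydronaphthalene-1-carboxylate
Conditions: Pd(OAc)2 (1.05 equiv), MeCN, rt
Reagents that add atoms: none
Why: Saegusa–Ito oxidation, in which β-hydride elimination can only take H8, should restore the C7=C8 enone now carrying C17 under neutral conditions that do not epimerise C9.

Step 11
Reactants: 19 2,2,2-trifluoroethyl (1S,4aR,8aR)-2-{[(4-methoxyphenyl)methoxy]methyl}-5,5,8a-trimethyl-4-oxo-1,4,4a,5,6,7,8,8a-octahydronaphthalene-1-carboxylate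
Product: 20 [(1S,4S,4aR,8aS)-4-hydroxy-2-{[(4-methoxyphenyl)methoxy]methyl}-5,5,8a-trimethyl-1,4,4a,5,6,7,8,8a-octahydronaphthalen-1-yl]methanol
Conditions: i-Bu2AlH (5 equiv), CH2Cl2, −78 to 0 °C; aq. potassium sodium tartrate
Reagents that add atoms: none
Why: Hydride reduction (1,2-reduction of the enone and reduction of the ester to the primary alcohol), in which hydride should reach C6 from the face opposite to the axial C10 and C4 methyl groups and so give the axial 6-alcohol cis to the C10 methyl.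

Step 12
Reactants: 20 [(1S,4S,4aR,8aS)-4-hydroxy-2-{[(4-methoxyphenyl)methoxy]methyl}-5,5,8a-trimethyl-1,4,4a,5,6,7,8,8a-octahydronaphthalen-1-yl]methanol
Product: 21 5-({[(1S,4S,4aR,8aR)-4-hydroxy-2-{[(4-methoxyphenyl)methoxy]methyl}-5,5,8a-trimethyl-1,4,4a,5,6,7,8,8a-octahydronaphthalen-1-yl]methyl}sulfanyl)-1-phenyl-1H-tetrazole
Conditions: 1-phenyl-1H-tetrazole-5-thiol, PPh3, DIAD, THF, 0 °C to rt
Reagents that add atoms: 1-phenyl-1H-tetrazole-5-thiol, Sc1nnnn1-c1ccccc1
Why: Mitsunobu thioetherification, in which only the primary C11 alcohol should be activated and displaced by the acidic thiol, the axial secondary allylic alcohol being too hindered.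

Step 13
Reactants: 21 5-({[(1S,4S,4aR,8aR)-4-hydroxy-2-{[(4-methoxyphenyl)methoxy]methyl}-5,5,8a-trimethyl-1,4,4a,5,6,7,8,8a-octahydronaphthalen-1-yl]methyl}sulfanyl)-1-phenyl-1H-tetrazole
Product: 22 5-({[(1S,4S,4aR,8aR)-4-acetoxy-2-{[(4-methoxyphenyl)methoxy]methyl}-5,5,8a-trimethyl-1,4,4a,5,6,7,8,8a-octahydronaphthalen-1-yl]methyl}sulfanyl)-1-phenyl-1H-tetrazole
Conditions: Ac2O, Et3N, DMAP (cat.), CH2Cl2, rt
Reagents that add atoms: acetic anhydride, CC(=O)OC(C)=O
Why: DMAP-catalysed acylation of the hindered secondary alcohol, which also protects this allylic position from oxidation in the later DDQ step.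

Step 14
Reactants: 22 5-({[(1S,4S,4aR,8aR)-4-acetoxy-2-{[(4-methoxyphenyl)methoxy]methyl}-5,5,8a-trimethyl-1,4,4a,5,6,7,8,8a-octahydronaphthalen-1-yl]methyl}sulfanyl)-1-phenyl-1H-tetrazole
Product: 23 5-({[(1S,4S,4aR,8aR)-4-acetoxy-2-{[(4-methoxyphenyl)methoxy]methyl}-5,5,8a-trimethyl-1,4,4a,5,6,7,8,8a-octahydronaphthalen-1-yl]methyl}sulfonyl)-1-phenyl-1H-tetrazole
Conditions: (NH4)6Mo7O24·4H2O (10 mol%), 30% H2O2, EtOH, 0 °C to rt
Reagents that add atoms: hydrogen peroxide, OO
Why: Molybdate-catalysed oxidation of the sulfide to the sulfone by peroxide, which should leave the trisubstituted alkene with its two allylic oxygen substituents untouched.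

Step 15
Reactants: 24 2-methyl-2-vinyloxirane (racemic); 13 (4-methoxyphenyl)methanol
Product: 25 (2S)-2-[(4-methoxyphenyl)methoxy]-2-methylbut-3-en-1-ol
Conditions: Pd2(dba)3·CHCl3 (1 mol%), (1R,2R)-N,N'-bis[2-(diphenylphosphino)benzoyl]cyclohexane-1,2-diamine (3 mol%), BEt3 (1 mol%), CH2Cl2, rt
Reagents that add atoms: none
Why: Palladium-catalysed dynamic kinetic asymmetric allylic etherification of the racemic vinyl epoxide, in which the interconverting π-allyl complexes are attacked by the boron-bound alkoxide at the more substituted terminus inside the chiral ligand pocket, should set the tertiary ether centre (later C13).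

Step 16
Reactants: 25 (2S)-2-[(4-methoxyphenyl)methoxy]-2-methylbut-3-en-1-ol
Product: 26 (2S)-2-[(4-methoxyphenyl)methoxy]-2-methylbut-3-enal
Conditions: Dess–Martin periodinane, NaHCO3, CH2Cl2, 0 °C to rt
Reagents that add atoms: none
Why: Dess–Martin oxidation of the primary alcohol to the aldehyde, whose α-carbon is fully substituted and cannot epimerise.

Step 17
Reactants: 23 5-({[(1S,4S,4aR,8aR)-4-acetoxy-2-{[(4-methoxyphenyl)methoxy]methyl}-5,5,8a-trimethyl-1,4,4a,5,6,7,8,8a-octahydronaphthalen-1-yl]methyl}sulfonyl)-1-phenyl-1H-tetrazole; 26 (2S)-2-[(4-methoxyphenyl)methoxy]-2-methylbut-3-enal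
Product: 27 (1S,4S,4aR,8aS)-4-acetoxy-1-[(1E,3S)-3-[(4-methoxyphenyl)methoxy]-3-methylpenta-1,4-dien-1-yl]-2-{[(4-methoxyphenyl)methoxy]methyl}-5,5,8a-trimethyl-1,4,4a,5,6,7,8,8a-octahydronaphthalene
Conditions: KN(SiMe3)2, DME, −60 °C to rt (base added to 23 and 26)
Reagents that add atoms: none
Why: Julia–Kocienski olefination (addition of the metallated tetrazolyl sulfone to the aldehyde, Smiles rearrangement, loss of SO2 and aryloxide), which with a tetrazolyl sulfone and an α-branched aldehyde should give the E C11=C12 alkene without touching any stereocentre.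

Step 18
Reactants: 27 (1S,4S,4aR,8aS)-4-acetoxy-1-[(1E,3S)-3-[(4-methoxyphenyl)methoxy]-3-methylpenta-1,4-dien-1-yl]-2-{[(4-methoxyphenyl)methoxy]methyl}-5,5,8a-trimethyl-1,4,4a,5,6,7,8,8a-octahydronaphthalene
Product: 28 (1S,4S,4aR,8aS)-4-acetoxy-2-(hydroxymethyl)-1-[(1E,3S)-3-hydroxy-3-methylpenta-1,4-dien-1-yl]-5,5,8a-trimethyl-1,4,4a,5,6,7,8,8a-octahydronaphthalene
Conditions: DDQ (3 equiv), CH2Cl2/pH 7 buffer, 0 °C
Reagents that add atoms: none
Why: Oxidative cleavage of both 4-methoxybenzyl ethers by DDQ (benzylic hydride abstraction and hydrolysis of the oxocarbenium ions) should free the primary C17 and tertiary C13 alcohols while the acetate at C6 stays.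

Step 19
Reactants: 28 (1S,4S,4aR,8aS)-4-acetoxy-2-(hydroxymethyl)-1-[(1E,3S)-3-hydroxy-3-methylpenta-1,4-dien-1-yl]-5,5,8a-trimethyl-1,4,4a,5,6,7,8,8a-octahydronaphthalene
Product: 29 [(1S,4S,4aR,8aS)-4-acetoxy-1-[(1E,3S)-3-hydroxy-3-methylpenta-1,4-dien-1-yl]-5,5,8a-trimethyl-1,4,4a,5,6,7,8,8a-octahydronaphthalen-2-yl]methyl acetate (CNP0103498.1)
Conditions: Ac2O, pyridine, 0 °C to rt
Reagents that add atoms: acetic anhydride, CC(=O)OC(C)=O
Why: Acylation of the primary allylic alcohol, chemoselective because the tertiary alcohol does not react with acetic anhydride in pyridine without forcing.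

Compound list

1 | (E)-pent-3-en-2-one | C/C=C/C(C)=O | starting material
2 | (E)-triisopropyl(penta-1,3-dien-2-yloxy)silane | C/C=C/C(=C)O[Si](C(C)C)(C(C)C)C(C)C | intermediate
3 | 2,2,2-trifluoroethyl prop-2-enoate | C=CC(=O)OCC(F)(F)F | starting material
4 | 2,2,2-trifluoroethyl (1R,2S)-2-methyl-4-[(triisopropylsilyl)oxy]cyclohex-3-ene-1-carboxylate | O=C(OCC(F)(F)F)[C@@H]1CCC(O[Si](C(C)C)(C(C)C)C(C)C)=C[C@@H]1C | intermediate
5 | 2,2,2-trifluoroethyl (1R)-2-methyl-4-oxocyclohex-2-ene-1-carboxylate | O=C(OCC(F)(F)F)[C@@H]1CCC(=O)C=C1C | intermediate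
6 | 5-bromo-2-methylpent-2-ene | CC(C)=CCCBr | starting material
7 | 5-bromo-2-methoxy-2-methylpentane | COC(C)(C)CCCBr | intermediate
8 | (4-methoxy-4-methylpentyl)magnesium bromide | COC(C)(C)CCC[Mg]Br | intermediate (not isolated)
9 | 2,2,2-trifluoroethyl (1R,2R)-2-(4-methoxy-4-methylpentyl)-2-methyl-4-[(trimethylsilyl)oxy]cyclohex-3-ene-1-carboxylate | O=C(OCC(F)(F)F)[C@@H]1CCC(O[Si](C)(C)C)=C[C@@]1(C)CCCC(C)(C)OC | intermediate
10 | 2,2,2-trifluoroethyl (1R,4aS,8aR)-5,5,8a-trimethyl-4-oxodecahydronaphthalene-1-carboxylate (cis-fused) | O=C(OCC(F)(F)F)[C@@H]1CCC(=O)[C@H]2C(C)(C)CCC[C@@]12C | intermediate (not isolated)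
11 | 2,2,2-trifluoroethyl (1R,4aR,8aR)-5,5,8a-trimethyl-4-oxodecahydronaphthalene-1-carboxylate (trans-fused) | O=C(OCC(F)(F)F)[C@@H]1CCC(=O)[C@@H]2C(C)(C)CCC[C@@]12C | intermediate
12 | 2,2,2-trifluoroethyl (1R,4aR,8aR)-5,5,8a-trimethyl-4-oxo-1,4,4a,5,6,7,8,8a-octahydronaphthalene-1-carboxylate | O=C(OCC(F)(F)F)[C@@H]1C=CC(=O)[C@@H]2C(C)(C)CCC[C@@]12C | intermediate
13 | (4-methoxyphenyl)methanol | COc1ccc(CO)cc1 | starting material
14 | tributyl(iodomethyl)stannane | CCCC[Sn](CCCC)(CCCC)CI | starting material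
15 | tributyl{[(4-methoxyphenyl)methoxy]methyl}stannane | CCCC[Sn](CCCC)(CCCC)COCc1ccc(OC)cc1 | intermediate
16 | {[(4-methoxyphenyl)methoxy]methyl}lithium | [Li]COCc1ccc(OC)cc1 | intermediate (not isolated)
17 | lithium bis{[(4-methoxyphenyl)methoxy]methyl}cuprate | [Li+].COc1ccc(COC[Cu-]COCc2ccc(OC)cc2)cc1 | intermediate (not isolated)
18 | 2,2,2-trifluoroethyl (1R,2S,4aR,8aR)-2-{[(4-methoxyphenyl)methoxy]methyl}-5,5,8a-trimethyl-4-[(trimethylsilyl)oxy]-1,2,4a,5,6,7,8,8a-octahydronaphthalene-1-carboxylate (C2 configuration as expected, inconsequential) | O=C(OCC(F)(F)F)[C@@H]1[C@@H](COCc3ccc(OC)cc3)C=C(O[Si](C)(C)C)[C@@H]2C(C)(C)CCC[C@@]12C | intermediate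
19 | 2,2,2-trifluoroethyl (1S,4aR,8aR)-2-{[(4-methoxyphenyl)methoxy]methyl}-5,5,8a-trimethyl-4-oxo-1,4,4a,5,6,7,8,8a-octahydronaphthalene-1-carboxylate | O=C(OCC(F)(F)F)[C@@H]1C(COCc3ccc(OC)cc3)=CC(=O)[C@@H]2C(C)(C)CCC[C@@]12C | intermediate
20 | [(1S,4S,4aR,8aS)-4-hydroxy-2-{[(4-methoxyphenyl)methoxy]methyl}-5,5,8a-trimethyl-1,4,4a,5,6,7,8,8a-octahydronaphthalen-1-yl]methanol | OC[C@@H]1C(COCc3ccc(OC)cc3)=C[C@H](O)[C@@H]2C(C)(C)CCC[C@@]12C | intermediate
21 | 5-({[(1S,4S,4aR,8aR)-4-hydroxy-2-{[(4-methoxyphenyl)methoxy]methyl}-5,5,8a-trimethyl-1,4,4a,5,6,7,8,8a-octahydronaphthalen-1-yl]methyl}sulfanyl)-1-phenyl-1H-tetrazole | c1ccccc1-n1nnnc1SC[C@@H]1C(COCc3ccc(OC)cc3)=C[C@H](O)[C@@H]2C(C)(C)CCC[C@@]12C | intermediate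
22 | 5-({[(1S,4S,4aR,8aR)-4-acetoxy-2-{[(4-methoxyphenyl)methoxy]methyl}-5,5,8a-trimethyl-1,4,4a,5,6,7,8,8a-octahydronaphthalen-1-yl]methyl}sulfanyl)-1-phenyl-1H-tetrazole | c1ccccc1-n1nnnc1SC[C@@H]1C(COCc3ccc(OC)cc3)=C[C@H](OC(C)=O)[C@@H]2C(C)(C)CCC[C@@]12C | intermediate
23 | 5-({[(1S,4S,4aR,8aR)-4-acetoxy-2-{[(4-methoxyphenyl)methoxy]methyl}-5,5,8a-trimethyl-1,4,4a,5,6,7,8,8a-octahydronaphthalen-1-yl]methyl}sulfonyl)-1-phenyl-1H-tetrazole | c1ccccc1-n1nnnc1S(=O)(=O)C[C@@H]1C(COCc3ccc(OC)cc3)=C[C@H](OC(C)=O)[C@@H]2C(C)(C)CCC[C@@]12C | intermediate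
24 | 2-methyl-2-vinyloxirane (racemic) | C=CC1(C)CO1 | starting material
25 | (2S)-2-[(4-methoxyphenyl)methoxy]-2-methylbut-3-en-1-ol | C=C[C@](C)(OCc1ccc(OC)cc1)CO | intermediate
26 | (2S)-2-[(4-methoxyphenyl)methoxy]-2-methylbut-3-enal | C=C[C@](C)(OCc1ccc(OC)cc1)C=O | intermediate
27 | (1S,4S,4aR,8aS)-4-acetoxy-1-[(1E,3S)-3-[(4-methoxyphenyl)methoxy]-3-methylpenta-1,4-dien-1-yl]-2-{[(4-methoxyphenyl)methoxy]methyl}-5,5,8a-trimethyl-1,4,4a,5,6,7,8,8a-octahydronaphthalene | C=C[C@](C)(OCc1ccc(OC)cc1)/C=C/[C@@H]1C(COCc3ccc(OC)cc3)=C[C@H](OC(C)=O)[C@@H]2C(C)(C)CCC[C@@]12C | intermediate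
28 | (1S,4S,4aR,8aS)-4-acetoxy-2-(hydroxymethyl)-1-[(1E,3S)-3-hydroxy-3-methylpenta-1,4-dien-1-yl]-5,5,8a-trimethyl-1,4,4a,5,6,7,8,8a-octahydronaphthalene | C=C[C@](C)(O)/C=C/[C@@H]1C(CO)=C[C@H](OC(C)=O)[C@@H]2C(C)(C)CCC[C@@]12C | intermediate
29 | [(1S,4S,4aR,8aS)-4-acetoxy-1-[(1E,3S)-3-hydroxy-3-methylpenta-1,4-dien-1-yl]-5,5,8a-trimethyl-1,4,4a,5,6,7,8,8a-octahydronaphthalen-2-yl]methyl acetate (labdane numbering 5R,6S,9S,10S,13S) | C=C[C@](C)(O)/C=C/[C@@H]1C(COC(C)=O)=C[C@H](OC(C)=O)[C@@H]2C(C)(C)CCC[C@@]12C | target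

Total step count: 19. Longest linear sequence: 15 steps (steps 1, 2, 3, 5, 6, 7, 9, 10, 11, 12, 13, 14, 17, 18, 19).

Steps most likely to fail

Step 6 (key step). What may go wrong: the enol ether may lose its silyl group by protonation before the C–C bond forms. The free ketone can then be attacked at its carbonyl carbon by the alkene that arises from proton loss of the cation (Prins-type closure to a bridged alcohol). The ring fusion may also equilibrate incompletely. The fallback sets out from 5 and returns at 11, and closes ring A by carbonyl chemistry instead of a cation. The Grignard reagent [3-(2-methyl-1,3-dioxolan-2-yl)propyl]magnesium chloride F1 (from commercial 2-(3-chloropropyl)-2-methyl-1,3-dioxolane and Mg) is added to 5 as its organocopper–BF3 reagent (CuI, BF3·OEt2, THF, −78 °C), again anti to the ester, to give the ketal ketone 2,2,2-trifluoroethyl (1R,2R)-2-methyl-2-[3-(2-methyl-1,3-dioxolan-2-yl)propyl]-4-oxocyclohexane-1-carboxylate F2. p-TsOH·H2O in wet toluene at 80 °C removes the ketal and effects the Robinson-type intramolecular aldol condensation between C5 and the side-chain ketone to give the C4=C5 enone 2,2,2-trifluoroethyl (1R,8aS)-5,8a-dimethyl-4-oxo-1,2,3,4,6,7,8,8a-octahydronaphthalene-1-carboxylate F3. Me2CuLi with BF3·OEt2 then adds methyl to C4, with no stereochemical issue because C4 becomes the gem-dimethyl carbon, and protonation followed by DBU equilibration at C5 gives 11.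

Step 5. What may go wrong: 1,4-addition at the fully substituted β-carbon may be slow, so that the Grignard reagent instead removes the acidic C9 hydrogen (racemising 5) or attacks the activated ester; the anti selectivity may also erode. The fallback sets out from 5 and returns at 11 by a non-basic Lewis-acid route. Hosomi–Sakurai conjugate allylation (allyltrimethylsilane, TiCl4, CH2Cl2, −78 °C), anti to the ester, gives 2,2,2-trifluoroethyl (1R,2R)-2-methyl-4-oxo-2-(prop-2-en-1-yl)cyclohexane-1-carboxylate F4. Cross-metathesis with 2-methylbut-3-en-2-ol (second-generation Grubbs catalyst, CH2Cl2, 40 °C) gives the (E)-allylic tertiary alcohol 2,2,2-trifluoroethyl (1R,2R)-2-[(2E)-4-hydroxy-4-methylpent-2-en-1-yl]-2-methyl-4-oxocyclohexane-1-carboxylate F5. Hydrogenation (H2, Pd on carbon, EtOAc) gives 2,2,2-trifluoroethyl (1R,2R)-2-(4-hydroxy-4-methylpentyl)-2-methyl-4-oxocyclohexane-1-carboxylate F6. TfOH in CH2Cl2 at −20 °C ionises the tertiary alcohol, the ketone closes ring A through the only enol that can reach C4, and DBU equilibration gives 11.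

Step 17. What may go wrong: the neopentyl-type sulfonyl carbanion may add slowly to the fully α-substituted aldehyde, the base may attack the acetate, and the E selectivity may erode. The fallback sets out from 20 and 25 and returns at 27, with the roles of the two partners exchanged. 20 is oxidised at the primary alcohol only (TEMPO, PhI(OAc)2, CH2Cl2) to (1S,4S,4aR,8aR)-4-hydroxy-2-{[(4-methoxyphenyl)methoxy]methyl}-5,5,8a-trimethyl-1,4,4a,5,6,7,8,8a-octahydronaphthalene-1-carbaldehyde F7. 25 is converted by Mitsunobu reaction with 1-phenyl-1H-tetrazole-5-thiol (PPh3, DIAD) into 5-{[(2S)-2-[(4-methoxyphenyl)methoxy]-2-methylbut-3-en-1-yl]sulfanyl}-1-phenyl-1H-tetrazole F8, which is oxidised ((NH4)6Mo7O24·4H2O, H2O2, EtOH) to 5-{[(2S)-2-[(4-methoxyphenyl)methoxy]-2-methylbut-3-en-1-yl]sulfonyl}-1-phenyl-1H-tetrazole F9. Julia–Kocienski olefination of F7 with F9 (KN(SiMe3)2, 2.2 equiv, DME, −60 °C) gives (1S,4S,4aR,8aS)-1-[(1E,3S)-3-[(4-methoxyphenyl)methoxy]-3-methylpenta-1,4-dien-1-yl]-2-{[(4-methoxyphenyl)methoxy]methyl}-5,5,8a-trimethyl-1,4,4a,5,6,7,8,8a-octahydronaphthalen-4-ol F10, and acetylation (Ac2O, Et3N, DMAP) gives 27.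

Further compounds

F1 | step 6 | [3-(2-methyl-1,3-dioxolan-2-yl)propyl]magnesium chloride | CC1(CCC[Mg]Cl)OCCO1
F2 | step 6 | 2,2,2-trifluoroethyl (1R,2R)-2-methyl-2-[3-(2-methyl-1,3-dioxolan-2-yl)propyl]-4-oxocyclohexane-1-carboxylate | O=C(OCC(F)(F)F)[C@@H]1CCC(=O)C[C@@]1(C)CCCC1(C)OCCO1
F3 | step 6 | 2,2,2-trifluoroethyl (1R,8aS)-5,8a-dimethyl-4-oxo-1,2,3,4,6,7,8,8a-octahydronaphthalene-1-carboxylate | O=C(OCC(F)(F)F)[C@@H]1CCC(=O)C2=C(C)CCC[C@@]12C
F4 | step 5 | 2,2,2-trifluoroethyl (1R,2R)-2-methyl-4-oxo-2-(prop-2-en-1-yl)cyclohexane-1-carboxylate | O=C(OCC(F)(F)F)[C@@H]1CCC(=O)C[C@@]1(C)CC=C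
F5 | step 5 | 2,2,2-trifluoroethyl (1R,2R)-2-[(2E)-4-hydroxy-4-methylpent-2-en-1-yl]-2-methyl-4-oxocyclohexane-1-carboxylate | O=C(OCC(F)(F)F)[C@@H]1CCC(=O)C[C@@]1(C)C/C=C/C(C)(C)O
F6 | step 5 | 2,2,2-trifluoroethyl (1R,2R)-2-(4-hydroxy-4-methylpentyl)-2-methyl-4-oxocyclohexane-1-carboxylate | O=C(OCC(F)(F)F)[C@@H]1CCC(=O)C[C@@]1(C)CCCC(C)(C)O
F7 | step 17 | (1S,4S,4aR,8aR)-4-hydroxy-2-{[(4-methoxyphenyl)methoxy]methyl}-5,5,8a-trimethyl-1,4,4a,5,6,7,8,8a-octahydronaphthalene-1-carbaldehyde | O=C[C@@H]1C(COCc3ccc(OC)cc3)=C[C@H](O)[C@@H]2C(C)(C)CCC[C@@]12C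
F8 | step 17 | 5-{[(2S)-2-[(4-methoxyphenyl)methoxy]-2-methylbut-3-en-1-yl]sulfanyl}-1-phenyl-1H-tetrazole | C=C[C@](C)(OCc1ccc(OC)cc1)CSc1nnnn1-c1ccccc1
F9 | step 17 | 5-{[(2S)-2-[(4-methoxyphenyl)methoxy]-2-methylbut-3-en-1-yl]sulfonyl}-1-phenyl-1H-tetrazole | C=C[C@](C)(OCc1ccc(OC)cc1)CS(=O)(=O)c1nnnn1-c1ccccc1
F10 | step 17 | (1S,4S,4aR,8aS)-1-[(1E,3S)-3-[(4-methoxyphenyl)methoxy]-3-methylpenta-1,4-dien-1-yl]-2-{[(4-methoxyphenyl)methoxy]methyl}-5,5,8a-trimethyl-1,4,4a,5,6,7,8,8a-octahydronaphthalen-4-ol | C=C[C@](C)(OCc1ccc(OC)cc1)/C=C/[C@@H]1C(COCc3ccc(OC)cc3)=C[C@H](O)[C@@H]2C(C)(C)CCC[C@@]12C
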